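## Analysis of the target

The target (C28H24O5) is a 19-membered macrocyclic bis(bibenzyl) of the marchantin type. Four benzene rings are joined in a circle: ring A (a 1,2,4-trisubstituted phenol), ring B (a meta-phenylene), ring C (a 1,3,4,5-tetrasubstituted catechol) and ring D (a para-phenylene). The links are two diaryl ether oxygens (A–O–B and C–O–D) and two ethano bridges (A–CH2CH2–D and B–CH2CH2–C). There is no stereocenter and no double bond, so no stereochemical relationship has to be set. The sensitive groups are the three free phenols, above all the catechol at C3/C4 of ring C, which oxidises easily in air under base and should therefore be unmasked only in the last step. The synthesis is hard for two reasons: a large ring containing a rigid para-phenylene unit must be closed, and both diaryl ethers sit at carbons that are electron-rich and not activated in the target. The strategy rests on ring C (bridge carbon C1, hydroxyls at C3 and C4, aryloxy at C5), where the ether carbon C5 is the direct neighbour of the hydroxyl-bearing C4. A formyl group at C4 can therefore make C5 electrophilic for a ring-closing etherification and can afterwards be oxidised to the C4 hydroxyl, so the activating group ends as an atom of the target.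

## Retrosynthetic reasoning

**21 from 20.** The last disconnection is at the two O–CH3 bonds (ring A and C3 of ring C). Methyl ethers are chosen because they survive base, organolithium, hydrogenation and peracid. The forward reaction is a Lewis-acid demethylation that must leave both diaryl ethers intact.

**20 from 18 (through formate 19).** The C4–O bond is traced back to a C4–CHO bond. This places a carbonyl acceptor ortho to C5 at the cost of one oxidation. The forward step needs aryl migration to a peroxide oxygen, which the two ortho oxygens favour. The alkaline peroxide form of this oxidation needs a free ortho or para hydroxyl, which 18 lacks, so the peracid form with cleavage of the formate is planned.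

**18 from 16 (key disconnection).** The C5–O bond between ring C and the ring D oxygen is cut. This one cut opens the macrocycle and makes a diaryl ether without copper. The nucleophile it releases is the unhindered para-alkylphenol of ring D. Ring A has the same ortho relation between its hydroxyl and its ether carbon, but only in ring C does the activating carbon lie between two heteroatom substituents (F at C5 and OMe at C3 in the precursor), so a formyl group can be placed there by lithiation with certainty. Closing the ring at an ethano bridge instead would leave the crowded C5 ether to a copper coupling. The forward reaction must displace fluoride only, and do so within the molecule.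

**16 from 13 (through 14 and 15).** The C4–CHO bond is cut back to C4–H. C4 lies between fluorine and methoxy and is the most acidic ring position, so ortho-lithiation and formylation should be regioselective. The step is placed late so that the substitution-active fluoroaldehyde exists only directly before ring closure and never meets a phenoxide under copper coupling or a hydrogenation catalyst. The ring D hydroxyl is carried through as its lithium salt.

**13 from 12.** Both ethano bridges and the free ring D hydroxyl come from one catalytic hydrogenation of a bis-stilbene benzyl ether. Alkene geometry is therefore irrelevant in everything before.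

**12 from 9 and 10 (through ylide 11).** The B–C bridge is cut at its double bond, a Wittig olefination. Ring C enters as the purchased aldehyde 10 with fluorine and methoxy already in place. Salt 9 comes from alcohol 7 through bromide 8.

**7 from 2 and 5 (through ylide 6).** The A–D bridge is cut in the same way. Salt 2 comes from chloride 1. The benzylic hydroxyl of 5 stays free because it is far too weakly acidic to quench the ylide.

**5 from 3 and 4.** The A–O–B ether is cut at the ring A carbon. The bromide of 3 is meta to the formyl group and not activated, so a copper-catalysed Ullmann coupling is needed. It is done first, on the two smallest pieces, so that the least predictable coupling risks no advanced material. The forward reaction must arylate the phenol of 4 and not its benzylic hydroxyl.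

## Alternatives that were turned down

**Alternative 1:** Ring C is built de novo; the disconnection cuts its C1–C2 and C5–C6 bonds. In the forward key step the chlorocyclobutenone A2 and the α-stannyl alkene A3 undergo Stille coupling (PdCl2(PhCN)2, a divalent palladium precatalyst, with tri(2-furyl)phosphine). The resulting vinylcyclobutenone opens by a 4π electrocyclic reaction to a dienylketene and closes by a 6π reaction to the phenol A1.
- For it: the three contiguous oxygens of ring C arrive fully differentiated (free hydroxyl at the future ether carbon, isopropyl ethers at the future catechol), the regiochemistry is fixed by construction, and the conditions are neutral.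
- Against it: ring C can be bought as an intact arene (10), so the benzannulation solves a problem the target does not pose. A1 is still open-chain: a hindered 2,3-dialkoxyphenol must then be arylated by a non-activated ring D partner and the macrocycle closed in yet another step, so the ring-closure risk is only postponed. A2 and A3 each need several steps, and tin is used stoichiometrically.
- Comparison: this route is stronger on oxygen differentiation (no formyl-to-hydroxyl oxidation, no organolithium on a late intermediate). The chosen route offers instead ether formation and ring closure in one step from four purchased arenes, and should be shorter by roughly five steps.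

**Alternative 2:** Ring A is carried at the cyclohexanone level; the disconnection is the bond between the ring B oxygen and the sp3 carbon alpha to the ketone. In the forward key step K2CO3 at high dilution lets the ring B phenoxide of the bromoketone A5 displace bromide, giving the macrocyclic 2-aryloxycyclohexanone A4 (racemic, cis). Dehydrogenative aromatisation would then turn the ketone into the ring A phenol.
- For it: SN2 substitution at an α-halo ketone is fast at mild temperature, needs neither copper nor an activating group, and the ketone oxygen becomes a target hydroxyl without protection.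
- Against it: an α-bromoketone under base is open to Favorskii rearrangement, elimination to the enone and enolisation. Two stereocenters are created only to be erased. The aromatisation must remove two equivalents of hydrogen from a macrocycle with four benzylic CH2 groups and electron-rich rings. A5 needs a saturated ring A precursor with its side chain, which costs extra steps, and the C–O–D ether still needs a copper coupling at the crowded ring C.
- Comparison: this route is stronger on the mildness of ring closure. The chosen route avoids the redox detour and the stereoisomer mixtures, keeps all rings aromatic throughout, and follows ring closure with two predictable steps.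

**Alternative 3:** The disconnection is the bond from C1 of ring C to its benzylic carbon, with the neighbouring bridge carbon as a ketone on ring B. In the forward key step Pd2(dba)3 (zerovalent palladium), Xantphos and NaOtBu arylate the methyl ketone enolate of A7 with its ring C bromide, giving the 19-membered deoxybenzoin A6.
- For it: the closure forms a C–C bond at a non-oxygenated position, both diaryl ethers are made beforehand on simple partners, and ring C carries both catechol oxygens from the start, so no lithiation and no Dakin step are needed.
- Against it: A6 is more acidic than the methyl ketone, so its enolate competes for a second, intermolecular arylation. The methyl ketone can self-condense under NaOtBu. High dilution slows oxidative addition into an electron-rich bromide while the catalyst decays. After closure the carbonyl must be removed in extra steps.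
- Comparison: this route is equal or stronger on convergence and on the supply of ring C oxygenation. The chosen route offers a catalyst-free, unimolecular closure whose rate does not depend on catalyst concentration, and an activating group that becomes a target atom instead of being deleted.

Key step: step 9

Remark on the chemistry: the macrocycle is assumed to be conformationally mobile, with no stable atropisomers. All Wittig products are carried as E/Z mixtures because both double bonds are hydrogenated in step 7.

## Route

Step 1
Reactants: 1 4-(benzyloxy)benzyl chloride
Product: 2 [4-(benzyloxy)benzyl]triphenylphosphonium chloride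
Conditions: PPh3, toluene, reflux
Reagents that add atoms: triphenylphosphine, c1ccc(cc1)P(c1ccccc1)c1ccccc1
Why: SN2 quaternisation of the phosphine by a benzylic chloride (phosphonium salt formation for a Wittig reaction); the salt should precipitate from hot toluene and be used after filtration.

Step 2
Reactants: 3 3-bromo-4-methoxybenzaldehyde; 4 3-hydroxybenzyl alcohol
Product: 5 3-[3-(hydroxymethyl)phenoxy]-4-methoxybenzaldehyde
Conditions: CuI (10 mol%), picolinic acid (20 mol%), K3PO4, DMSO, 90 °C
Reagents that add atoms: none
Why: Ullmann-type diaryl ether synthesis catalysed by monovalent copper with picolinic acid as ligand, a system that tolerates an ortho substituent on the bromide; K3PO4 deprotonates only the phenol, so arylation should occur at the phenolic oxygen and not at the benzylic hydroxyl, and the aldehyde is inert.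

Step 3
Reactants: 2 [4-(benzyloxy)benzyl]triphenylphosphonium chloride; 5 3-[3-(hydroxymethyl)phenoxy]-4-methoxybenzaldehyde
Product: 7 (3-{5-[2-(4-benzyloxyphenyl)ethenyl]-2-methoxyphenoxy}phenyl)methanol (E/Z mixture), via benzylidenephosphorane 6 (not isolated)
Conditions: KOtBu, THF, 0 °C; then 5, 0 °C to rt
Reagents that add atoms: none
Why: Wittig olefination of an aromatic aldehyde with a semi-stabilised benzylic ylide; the benzylic hydroxyl of 5 is much less acidic than the phosphonium salt and does not quench 6, and the E/Z mixture is of no consequence because the double bond is hydrogenated in step 7.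

Step 4
Reactants: 7 (3-{5-[2-(4-benzyloxyphenyl)ethenyl]-2-methoxyphenoxy}phenyl)methanol
Product: 8 4-[2-(4-benzyloxyphenyl)ethenyl]-2-[3-(bromomethyl)phenoxy]-1-methoxybenzene (E/Z mixture)
Conditions: CBr4, PPh3, CH2Cl2, 0 °C
Reagents that add atoms: carbon tetrabromide, BrC(Br)(Br)Br
Why: Appel reaction; the alcohol is activated as an alkoxyphosphonium ion and displaced by bromide under neutral conditions that leave the stilbene, the benzyl ether and the diaryl ether untouched.

Step 5
Reactants: 8 4-[2-(4-benzyloxyphenyl)ethenyl]-2-[3-(bromomethyl)phenoxy]-1-methoxybenzene
Product: 9 (3-{5-[2-(4-benzyloxyphenyl)ethenyl]-2-methoxyphenoxy}benzyl)triphenylphosphonium bromide (E/Z mixture)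
Conditions: PPh3, toluene, reflux
Reagents that add atoms: triphenylphosphine, c1ccc(cc1)P(c1ccccc1)c1ccccc1
Why: SN2 quaternisation of the phosphine by a primary benzylic bromide, the standard entry to a benzylic Wittig salt; no other electrophilic site is present.

Step 6
Reactants: 9 (3-{5-[2-(4-benzyloxyphenyl)ethenyl]-2-methoxyphenoxy}benzyl)triphenylphosphonium bromide; 10 3-fluoro-5-methoxybenzaldehyde
Product: 12 4-[2-(4-benzyloxyphenyl)ethenyl]-2-{3-[2-(3-fluoro-5-methoxyphenyl)ethenyl]phenoxy}-1-methoxybenzene (mixture of alkene isomers), via ylide 11 (not isolated)
Conditions: KOtBu, THF, 0 °C; then 10, 0 °C to rt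
Reagents that add atoms: none
Why: second Wittig olefination; the fluorine of 10 is meta to the formyl group and not activated towards tert-butoxide, so only the aldehyde reacts, and the alkene geometry is again irrelevant.

Step 7
Reactants: 12 4-[2-(4-benzyloxyphenyl)ethenyl]-2-{3-[2-(3-fluoro-5-methoxyphenyl)ethenyl]phenoxy}-1-methoxybenzene
Product: 13 4-[2-(3-{3-[2-(3-fluoro-5-methoxyphenyl)ethyl]phenoxy}-4-methoxyphenyl)ethyl]phenol
Conditions: H2 (1 atm), 10% Pd/C, EtOAc/MeOH, rt
Reagents that add atoms: none
Why: heterogeneous catalytic hydrogenation saturates both stilbene double bonds and hydrogenolyses the benzyl ether in the same operation; the aryl fluoride, the methyl ethers and the diaryl ether are stable to Pd/C at 1 atm.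

Step 8
Reactants: 13 4-[2-(3-{3-[2-(3-fluoro-5-methoxyphenyl)ethyl]phenoxy}-4-methoxyphenyl)ethyl]phenol
Product: 16 2-fluoro-4-[2-(3-{5-[2-(4-hydroxyphenyl)ethyl]-2-methoxyphenoxy}phenyl)ethyl]-6-methoxybenzaldehyde, via dilithio species 14 (not isolated), via lithium aminoalkoxide 15 (not isolated)
Conditions: n-BuLi (2.3 equiv), THF, −78 °C; DMF, −78 °C to 0 °C; aq NH4Cl
Reagents that add atoms: N,N-dimethylformamide, CN(C)C=O
Why: directed ortho-metalation followed by formylation; the first equivalent of n-BuLi makes the lithium phenoxide and the second removes the proton at C4 of ring C, the only position flanked by both fluorine and methoxy and so by far the most acidic; DMF traps 14 as the tetrahedral adduct 15, which releases the aldehyde only on aqueous work-up, and holding −78 °C until the quench prevents loss of LiF to an aryne.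

Step 9
Reactants: 16 2-fluoro-4-[2-(3-{5-[2-(4-hydroxyphenyl)ethyl]-2-methoxyphenoxy}phenyl)ethyl]-6-methoxybenzaldehyde
Product: 18 macrocyclic aldehyde (19-membered ring; ring C with CHO at C4 and OMe at C3; ring A with OMe), via potassium phenoxide 17 (not isolated)
Conditions: K2CO3, amine-free DMF, 110 °C, slow addition of 16 to about 0.002 M
Reagents that add atoms: none
Why: This is an intramolecular SNAr (addition–elimination) macro-etherification, the ring-closing counterpart of the well-known coupling of phenoxides with ortho-fluorobenzaldehydes. K2CO3 converts the ring D phenol into phenoxide 17, which adds at C5 of ring C ipso to fluorine; the negative charge of the σ-adduct is delocalised onto the oxygen of the ortho formyl group, and loss of fluoride restores the arene and gives the C5–O bond. This single bond closes the 19-membered ring end to end, between chain termini joined by two flexible ethano hinges. No stereocenter is formed. The step needs selectivity between the two positions ortho to the formyl group: fluoride is a far better leaving group in SNAr than methoxide, so substitution should occur at C5 only. The only phenol in 16 is on ring D and the aldehyde has no α-hydrogen, so there is no competing nucleophile or enolisation. Ring closure must beat chain growth, which the slow addition and low concentration address. Amine-free solvent limits attack of dimethylamine on the C–F carbon.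

Step 10
Reactants: 18 macrocyclic aldehyde
Product: 20 macrocyclic phenol (ring C with OH at C4 and OMe at C3; ring A with OMe), via aryl formate 19 (not isolated)
Conditions: mCPBA, CH2Cl2, 0 °C to rt; Na2SO3 wash; K2CO3, MeOH, rt
Reagents that add atoms: meta-chloroperoxybenzoic acid, OOC(=O)c1cccc(Cl)c1
Why: Dakin oxidation in its peracid (Baeyer–Villiger type) form; the peracid adds to the formyl group and the aryl group, made electron-rich by its two ortho oxygens, migrates to oxygen in preference to hydride to give formate 19, which is methanolysed to the phenol; the alkaline hydrogen peroxide form is not used because it depends on a free ortho or para hydroxyl, which 18 lacks.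

Step 11
Reactants: 20 macrocyclic phenol
Product: 21 target macrocycle (ring A phenol; ring C 3,4-diol)
Conditions: BBr3 (5 equiv), CH2Cl2, −78 °C to rt; degassed H2O
Reagents that add atoms: none
Why: Lewis-acid ether cleavage; BBr3 coordinates each methoxy oxygen and bromide removes the methyl group by SN2, whereas the diaryl ethers offer no alkyl carbon and survive; work-up under argon limits air oxidation of the catechol.

## Compound list

1 | 4-(benzyloxy)benzyl chloride | ClCc1ccc(OCc2ccccc2)cc1 | starting material
2 | [4-(benzyloxy)benzyl]triphenylphosphonium chloride | [Cl-].c1ccc(cc1)[P+](Cc1ccc(OCc2ccccc2)cc1)(c1ccccc1)c1ccccc1 | intermediate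
3 | 3-bromo-4-methoxybenzaldehyde | COc1ccc(C=O)cc1Br | starting material
4 | 3-hydroxybenzyl alcohol | OCc1cccc(O)c1 | starting material
5 | 3-[3-(hydroxymethyl)phenoxy]-4-methoxybenzaldehyde | COc1ccc(C=O)cc1Oc1cccc(CO)c1 | intermediate
6 | [4-(benzyloxy)benzylidene]triphenylphosphorane (not isolated) | c1ccc(cc1)P(=Cc1ccc(OCc2ccccc2)cc1)(c1ccccc1)c1ccccc1 | intermediate
7 | (3-{5-[2-(4-benzyloxyphenyl)ethenyl]-2-methoxyphenoxy}phenyl)methanol, E/Z mixture | COc1ccc(C=Cc2ccc(OCc3ccccc3)cc2)cc1Oc1cccc(CO)c1 | intermediate
8 | 4-[2-(4-benzyloxyphenyl)ethenyl]-2-[3-(bromomethyl)phenoxy]-1-methoxybenzene, E/Z mixture | COc1ccc(C=Cc2ccc(OCc3ccccc3)cc2)cc1Oc1cccc(CBr)c1 | intermediate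
9 | (3-{5-[2-(4-benzyloxyphenyl)ethenyl]-2-methoxyphenoxy}benzyl)triphenylphosphonium bromide, E/Z mixture | [Br-].COc1ccc(C=Cc2ccc(OCc3ccccc3)cc2)cc1Oc1cccc(C[P+](c2ccccc2)(c2ccccc2)c2ccccc2)c1 | intermediate
10 | 3-fluoro-5-methoxybenzaldehyde | COc1cc(F)cc(C=O)c1 | starting material
11 | ylide of 9 (not isolated) | COc1ccc(C=Cc2ccc(OCc3ccccc3)cc2)cc1Oc1cccc(C=P(c2ccccc2)(c2ccccc2)c2ccccc2)c1 | intermediate
12 | 4-[2-(4-benzyloxyphenyl)ethenyl]-2-{3-[2-(3-fluoro-5-methoxyphenyl)ethenyl]phenoxy}-1-methoxybenzene, mixture of alkene isomers | COc1cc(F)cc(C=Cc2cccc(Oc3cc(C=Cc4ccc(OCc5ccccc5)cc4)ccc3OC)c2)c1 | intermediate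
13 | 4-[2-(3-{3-[2-(3-fluoro-5-methoxyphenyl)ethyl]phenoxy}-4-methoxyphenyl)ethyl]phenol | COc1cc(F)cc(CCc2cccc(Oc3cc(CCc4ccc(O)cc4)ccc3OC)c2)c1 | intermediate
14 | dilithio species of 13: lithium phenoxide on ring D, aryllithium at C4 of ring C (not isolated) | [Li]Oc1ccc(CCc2ccc(OC)c(Oc3cccc(CCc4cc(F)c([Li])c(OC)c4)c3)c2)cc1 | intermediate
15 | lithium α-(dimethylamino)alkoxide at C4 of ring C, with lithium phenoxide on ring D (not isolated) | [Li]Oc1ccc(CCc2ccc(OC)c(Oc3cccc(CCc4cc(F)c(C(O[Li])N(C)C)c(OC)c4)c3)c2)cc1 | intermediate
16 | 2-fluoro-4-[2-(3-{5-[2-(4-hydroxyphenyl)ethyl]-2-methoxyphenoxy}phenyl)ethyl]-6-methoxybenzaldehyde | COc1ccc(CCc2ccc(O)cc2)cc1Oc1cccc(CCc2cc(F)c(C=O)c(OC)c2)c1 | intermediate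
17 | potassium phenoxide of 16 (not isolated) | [K+].COc1ccc(CCc2ccc([O-])cc2)cc1Oc1cccc(CCc2cc(F)c(C=O)c(OC)c2)c1 | intermediate
18 | macrocyclic aldehyde: ring C with CHO at C4 and OMe at C3, ring A with OMe | COc1ccc2cc1Oc1cccc(c1)CCc1cc(OC)c(C=O)c(c1)Oc1ccc(cc1)CC2 | intermediate
19 | macrocyclic aryl formate at C4 of ring C (not isolated) | COc1ccc2cc1Oc1cccc(c1)CCc1cc(OC)c(OC=O)c(c1)Oc1ccc(cc1)CC2 | intermediate
20 | macrocyclic phenol: ring C with OH at C4 and OMe at C3, ring A with OMe | COc1ccc2cc1Oc1cccc(c1)CCc1cc(OC)c(O)c(c1)Oc1ccc(cc1)CC2 | intermediate
21 | target macrocycle: ring A phenol, ring C 3,4-diol | Oc1ccc2cc1Oc1cccc(c1)CCc1cc(O)c(O)c(c1)Oc1ccc(cc1)CC2 | target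

## Step count and least certain steps

Total: 11 steps. Longest linear sequence: 10 steps (steps 2 to 11, from 3 and 4 to 21); step 1 is the only step off this line.

**Step 9 (key step).** Chain growth by intermolecular etherification may compete with ring closure. The substitution may also be slow, because the C3 methoxy group donates into the formyl group and weakens its pull, and the solvent may slowly release amine that attacks the C–F carbon. The fallback gives up etherification as the ring-closing event and sets out from 7. Hydrogenation (H2, Pd/C) should give the phenol alcohol F1. Copper-catalysed Ullmann coupling (CuI, picolinic acid, K3PO4, DMSO) with purchased 3-bromo-4,5-dimethoxybenzaldehyde F2 should give the diaryl ether aldehyde F3. PPh3·HBr in refluxing MeCN should convert the benzylic alcohol into the phosphonium bromide F4. An intramolecular Wittig reaction at high dilution (NaOMe, CH2Cl2) should close the ring at the B–C bridge to the macrocyclic stilbene F5. Hydrogenation should give the macrocyclic trimethyl ether F6, and BBr3 brings the sequence back to the route at 21.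

**Step 8.** Metalation may be incomplete or misdirected if the lithium phenoxide ties up the base in mixed aggregates, and the ortho-fluoro aryllithium may lose lithium fluoride if the temperature rises. The fallback protects the phenol and sets out from 13. Silylation (TIPSCl, imidazole, DMF) should give the silyl ether F7. Lithiation with n-BuLi (1.1 equiv, THF, −78 °C) and DMF quench should give the silyl-protected fluoroaldehyde F8. Desilylation with TBAF buffered by AcOH (THF, 0 °C) returns to the route at 16.

**Step 2.** Coupling at the bromide flanked by the methoxy group may be slow, which would allow arylation of the benzylic hydroxyl or reduction of the C–Br bond to compete. The fallback reverses the roles of the partners and replaces 3 and 4. Purchased isovanillin F9 and purchased [3-(hydroxymethyl)phenyl]boronic acid F10 are joined by Chan–Lam coupling (Cu(OAc)2, pyridine, 4 Å molecular sieves, CH2Cl2, air, rt), which should arrive at 5.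

**Step 10.** Hydride migration instead of aryl migration in the peracid adduct would give the carboxylic acid, and the electron-rich phenol may be oxidised further once it is set free. The fallback swaps the order of the last two steps and sets out from 18. BBr3 should cleave both methyl ethers to the macrocyclic salicylaldehyde F11, whose free ortho hydroxyl makes it a classical Dakin substrate. Alkaline hydrogen peroxide (H2O2, NaOH, THF/H2O, 0 °C, under argon) should then give 21 directly.

## Further compounds

F1 | step 9 | 4-{2-[3-(3-(hydroxymethyl)phenoxy)-4-methoxyphenyl]ethyl}phenol | COc1ccc(CCc2ccc(O)cc2)cc1Oc1cccc(CO)c1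
F2 | step 9 | 3-bromo-4,5-dimethoxybenzaldehyde (purchased) | COc1cc(C=O)cc(Br)c1OC
F3 | step 9 | 3-(4-{2-[3-(3-(hydroxymethyl)phenoxy)-4-methoxyphenyl]ethyl}phenoxy)-4,5-dimethoxybenzaldehyde | COc1ccc(CCc2ccc(Oc3cc(C=O)cc(OC)c3OC)cc2)cc1Oc1cccc(CO)c1
F4 | step 9 | phosphonium bromide of F3 (benzylic CH2PPh3 on ring B) | [Br-].COc1ccc(CCc2ccc(Oc3cc(C=O)cc(OC)c3OC)cc2)cc1Oc1cccc(C[P+](c2ccccc2)(c2ccccc2)c2ccccc2)c1
F5 | step 9 | macrocyclic stilbene trimethyl ether (B–C bridge as CH=CH, E/Z mixture) | COc1ccc2cc1Oc1cccc(c1)C=Cc1cc(OC)c(OC)c(c1)Oc1ccc(cc1)CC2
F6 | step 9 | macrocyclic trimethyl ether | COc1ccc2cc1Oc1cccc(c1)CCc1cc(OC)c(OC)c(c1)Oc1ccc(cc1)CC2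
F7 | step 8 | triisopropylsilyl ether of 13 | COc1cc(F)cc(CCc2cccc(Oc3cc(CCc4ccc(O[Si](C(C)C)(C(C)C)C(C)C)cc4)ccc3OC)c2)c1
F8 | step 8 | triisopropylsilyl ether of 16 | COc1ccc(CCc2ccc(O[Si](C(C)C)(C(C)C)C(C)C)cc2)cc1Oc1cccc(CCc2cc(F)c(C=O)c(OC)c2)c1
F9 | step 2 | isovanillin, 3-hydroxy-4-methoxybenzaldehyde (purchased) | COc1ccc(C=O)cc1O
F10 | step 2 | [3-(hydroxymethyl)phenyl]boronic acid (purchased) | OCc1cccc(c1)B(O)O
F11 | step 10 | macrocyclic salicylaldehyde: ring C with CHO at C4 and OH at C3, ring A phenol | Oc1ccc2cc1Oc1cccc(c1)CCc1cc(O)c(C=O)c(c1)Oc1ccc(cc1)CC2
A1 | alternative 1 | 3-{3-[2-(3-hydroxy-4,5-diisopropoxyphenyl)ethyl]phenoxy}-4-methoxybenzaldehyde | Oc1cc(CCc2cccc(Oc3cc(C=O)ccc3OC)c2)cc(OC(C)C)c1OC(C)C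
A2 | alternative 1 | 4-chloro-2,3-diisopropoxycyclobut-2-en-1-one | CC(C)OC1=C(OC(C)C)C(Cl)C1=O
A3 | alternative 1 | 3-{3-[3-(tributylstannyl)but-3-en-1-yl]phenoxy}-4-methoxybenzaldehyde | C=C(CCc1cccc(Oc2cc(C=O)ccc2OC)c1)[Sn](CCCC)(CCCC)CCCC
A4 | alternative 2 | macrocyclic 2-aryloxycyclohexanone, racemic cis (one enantiomer drawn) | O=C1CC[C@@H]2C[C@H]1Oc1cccc(c1)CCc1cc(OC)c(OC)c(c1)Oc1ccc(cc1)CC2
A5 | alternative 2 | seco 2-bromo-4-substituted cyclohexanone with free ring B phenol (racemic diastereomer mixture) | O=C1CCC(CCc2ccc(Oc3cc(CCc4cccc(O)c4)cc(OC)c3OC)cc2)CC1Br
A6 | alternative 3 | macrocyclic deoxybenzoin (ketone next to ring B) | COc1ccc2cc1Oc1cccc(c1)C(=O)Cc1cc(OC)c(OC)c(c1)Oc1ccc(cc1)CC2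
A7 | alternative 3 | seco methyl ketone on ring B with aryl bromide at C1 of ring C | CC(=O)c1cccc(Oc2cc(CCc3ccc(Oc4cc(Br)cc(OC)c4OC)cc3)ccc2OC)c1
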